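Disydonol A is cut at its two aryl–carbinol bonds, C1–C7 on the free-phenol ring A and C1′–C7′ on the hydroxymethyl ring B. Both (S)-carbinol carbons carry the same methyl and 4-methylpentyl groups, so one chiral-pool alcohol, (S)-6-methylheptan-2-ol, serves both. Its α-lithiated triisopropylbenzoate is added twice to an achiral benzyl aryl ether core that bears a boronic ester at C1 and at C1′. Two stereospecific boron-to-carbon aryl shifts then make both bonds and both stereocentres in one flask. The precursor is this silyl-protected bis(boronate), used as its neopentyl glycol ester with the ring-A phenol masked as a TIPS ether.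

Key step: step 9

Remarks on the chemistry (made before the route)
- Locants assumed: in ring A, C1 bears C7, C2 bears OH and C4 bears the CH2–O bridge. In ring B, C1′ bears C7′, C2′ bears the bridging oxygen and C4′ bears CH2OH.
- Stereochemical bookkeeping: both carbinol carbons of the target SMILES are (S). Lithiation (retention), borylation (retention), aryl shift (inversion) and oxidation (retention) turn an (S)-benzoate into an (S)-carbinol. (S)-Propylene oxide is therefore the correct source of chirality.
- Boron ligand: the tertiary α-oxy carbanion is very hindered, and this reaction type is established with slim neopentyl glycol boronic esters. The core therefore carries neopentyl glycol rather than pinacol on both boron atoms.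
- Protecting groups: an aryl TBS ether is labile to hydroxide and to carbonate. The phenol is therefore carried as the more base-stable TIPS ether, and the two halves are joined under neutral Mitsunobu conditions.
- Base: s-BuLi is kept below the amount of benzoate and is allowed to be used up before the core is added (its consumption can be followed by in situ IR). No free alkyllithium then reaches boron or the ArCH2O group.

Step 1
Reactants: 1 methyl 4-bromo-3-hydroxybenzoate
Product: 2 methyl 4-bromo-3-(triisopropylsilyloxy)benzoate
Conditions: TIPSCl, imidazole, DMF, rt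
Reagents that add atoms: triisopropylsilyl chloride, CC(C)[Si](Cl)(C(C)C)C(C)C
Why: Imidazole-mediated O-silylation of the acidic o-bromophenol is routine, and TIPS is preferred to TBS because an aryl TIPS ether withstands acetate at 90 °C, carbanions and alkaline peroxide later on while its bulk can turn towards C3–H, away from the future boron site.

Step 2
Reactants: 2 methyl 4-bromo-3-(triisopropylsilyloxy)benzoate
Product: 3 [4-bromo-3-(triisopropylsilyloxy)phenyl]methanol
Conditions: DIBAL-H, CH2Cl2, −78 → 0 °C; aq. Rochelle salt
Reagents that add atoms: none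
Why: DIBAL-H reduction of an aromatic methyl ester to the benzylic alcohol leaves the aryl bromide and the silyl ether untouched at low temperature.

Step 3
Reactants: 3 [4-bromo-3-(triisopropylsilyloxy)phenyl]methanol; 1 methyl 4-bromo-3-hydroxybenzoate
Product: 4 methyl 4-bromo-3-{[4-bromo-3-(triisopropylsilyloxy)benzyl]oxy}benzoate
Conditions: PPh3, DIAD, THF, 0 °C → rt
Reagents that add atoms: none
Why: Mitsunobu etherification: the acidic o-bromophenol of 1 protonates the PPh3/DIAD betaine and its phenoxide displaces the primary benzylic oxyphosphonium ion of 3 by SN2 under neutral conditions, which saves a bromination step and avoids carbonate bases that could strip or transfer the aryl silyl group.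

Step 4
Reactants: 4 methyl 4-bromo-3-{[4-bromo-3-(triisopropylsilyloxy)benzyl]oxy}benzoate
Product: 5 (4-bromo-3-{[4-bromo-3-(triisopropylsilyloxy)benzyl]oxy}phenyl)methanol
Conditions: DIBAL-H, CH2Cl2, −78 → 0 °C; aq. Rochelle salt
Reagents that add atoms: none
Why: A second DIBAL-H ester reduction turns the ring-B ester into the future hydroxymethyl group without touching the two aryl bromides, the benzyl aryl ether or the TIPS ether.

Step 5
Reactants: 5 (4-bromo-3-{[4-bromo-3-(triisopropylsilyloxy)benzyl]oxy}phenyl)methanol
Product: 6 tert-butyl[(4-bromo-3-{[4-bromo-3-(triisopropylsilyloxy)benzyl]oxy}benzyl)oxy]dimethylsilane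
Conditions: TBSCl, imidazole, CH2Cl2, rt
Reagents that add atoms: tert-butyldimethylsilyl chloride, CC(C)(C)[Si](C)(C)Cl
Why: Standard imidazole-mediated silylation of a primary benzylic alcohol removes the only acidic proton before the organometallic chemistry, and the TBS ether is stable to every step up to the final fluoride treatment.

Step 6
Reactants: 6 tert-butyl[(4-bromo-3-{[4-bromo-3-(triisopropylsilyloxy)benzyl]oxy}benzyl)oxy]dimethylsilane; 7 bis(neopentyl glycolato)diboron
Product: 8 achiral bis(neopentyl glycol boronate) core (both Br of 6 replaced by 5,5-dimethyl-1,3,2-dioxaborinan-2-yl)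
Conditions: 7 (3 equiv), Pd(dppf)Cl2·CH2Cl2 (cat.), KOAc, 1,4-dioxane, 90 °C
Reagents that add atoms: none
Why: Miyaura borylation: Pd(0) inserts into each C–Br bond and acetate-assisted transmetalation with 7 followed by reductive elimination gives the aryl boronates, the small neopentyl glycol diboron suiting ortho-substituted bromides and KOAc being too weak a base to start Suzuki coupling or to harm the silyl ethers.

Step 7
Reactants: 9 1-bromo-3-methylbutane; 10 (S)-propylene oxide
Product: 12 (S)-6-methylheptan-2-ol, via 3-methylbutylmagnesium bromide 11 (not isolated)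
Conditions: Mg, THF; then CuI (cat.), 10, THF, −30 → 0 °C
Reagents that add atoms: none
Why: Copper-catalysed SN2 opening of a terminal epoxide by a Grignard reagent takes place at the unsubstituted CH2, so the C–O bond of the stereocentre is never broken and the (S) configuration of 10 is carried unchanged into 12.

Step 8
Reactants: 12 (S)-6-methylheptan-2-ol; 13 2,4,6-triisopropylbenzoyl chloride
Product: 15 (S)-6-methylheptan-2-yl 2,4,6-triisopropylbenzoate, via sodium (S)-6-methylheptan-2-olate 14 (not isolated)
Conditions: NaH, THF, 0 °C → rt; then 13, reflux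
Reagents that add atoms: none
Why: O-acylation of a preformed alkoxide with a hindered aroyl chloride (nucleophilic acyl substitution) forms the ester at the acyl carbon only, so the carbinol C–O bond and its (S) configuration are retained.

Step 9
Reactants: 15 (S)-6-methylheptan-2-yl 2,4,6-triisopropylbenzoate (4 equiv); 8 achiral bis(neopentyl glycol boronate) core (1 equiv)
Product: 18 (R,R)-bis(tertiary benzylic neopentyl glycol boronate), via lithiated benzoate 16 (not isolated), via dilithium bis-ate complex 17 (not isolated)
Conditions: 15, s-BuLi (3.2 equiv), TMEDA, CPME, −60 °C; then 8 in CPME, −60 °C → 50 °C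
Reagents that add atoms: none
Why: s-BuLi/TMEDA removes the carbinol proton of 15 under direction of the hindered ester carbonyl and gives the chelated, configurationally stable tertiary organolithium 16 with retention; because s-BuLi is substoichiometric to 15, no free base meets the boron atoms or the ArCH2O group of 8. Each boron of 8 captures one molecule of 16 with retention to give 17, and on warming each aryl group shifts from boron to carbon antiperiplanar to the departing triisopropylbenzoate, which inverts that carbon and forms C1–C7 and C1′–C7′. The closest known reaction type is the lithiation–borylation of triisopropylbenzoates of secondary dialkyl carbinols with neopentyl glycol boronic esters, run here at two boron centres of one molecule, and no ring is closed. C7 and C7′ are both controlled only by the configuration of 15 (retention, retention, inversion), so (S)-15 should give the (R,R)-bis(boronate). The step needs full stereospecificity, complete reaction at both hindered boron atoms and aryl rather than ring-oxygen migration; the non-benzylic carbanion neither racemises nor dissociates again from boron, the slim neopentyl glycol esters admit the tertiary nucleophile, and the electron-rich oxygenated aryl groups are good migrating groups.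

Step 10
Reactants: 18 (R,R)-bis(tertiary benzylic neopentyl glycol boronate)
Product: 19 (S,S)-bis(tertiary alcohol) with TIPS and TBS ethers intact
Conditions: 30% aq. H2O2, 2 M NaOH, THF, 0 °C → rt
Reagents that add atoms: hydrogen peroxide, OO
Why: Boronic ester oxidation: hydroperoxide adds to each boron and the tertiary carbon shifts from boron to oxygen with retention, turning (R,R)-18 into the (S,S)-diol (descriptor change by priority only), while the hindered aryl TIPS ether, the primary TBS ether and the benzyl aryl ether tolerate cold alkaline peroxide.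

Step 11
Reactants: 19 (S,S)-bis(tertiary alcohol) with TIPS and TBS ethers intact
Product: 20 Disydonol A
Conditions: TBAF, THF, 0 °C → rt; chromatography on Et3N-deactivated silica
Reagents that add atoms: none
Why: Fluoride-induced desilylation cleaves both Si–O bonds under non-acidic conditions that spare the ionisable tertiary benzylic alcohols, and it is placed after the oxidation because fluoride would protodeboronate a tertiary benzylic boronic ester.

Compound list
1 | methyl 4-bromo-3-hydroxybenzoate | COC(=O)c1ccc(Br)c(O)c1 | starting material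
2 | methyl 4-bromo-3-(triisopropylsilyloxy)benzoate | COC(=O)c1ccc(Br)c(O[Si](C(C)C)(C(C)C)C(C)C)c1 | intermediate
3 | [4-bromo-3-(triisopropylsilyloxy)phenyl]methanol | OCc1ccc(Br)c(O[Si](C(C)C)(C(C)C)C(C)C)c1 | intermediate
4 | methyl 4-bromo-3-{[4-bromo-3-(triisopropylsilyloxy)benzyl]oxy}benzoate | COC(=O)c1ccc(Br)c(OCc2ccc(Br)c(O[Si](C(C)C)(C(C)C)C(C)C)c2)c1 | intermediate
5 | (4-bromo-3-{[4-bromo-3-(triisopropylsilyloxy)benzyl]oxy}phenyl)methanol | OCc1ccc(Br)c(OCc2ccc(Br)c(O[Si](C(C)C)(C(C)C)C(C)C)c2)c1 | intermediate
6 | tert-butyl[(4-bromo-3-{[4-bromo-3-(triisopropylsilyloxy)benzyl]oxy}benzyl)oxy]dimethylsilane | CC(C)(C)[Si](C)(C)OCc1ccc(Br)c(OCc2ccc(Br)c(O[Si](C(C)C)(C(C)C)C(C)C)c2)c1 | intermediate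
7 | bis(neopentyl glycolato)diboron | CC1(C)COB(OC1)B1OCC(C)(C)CO1 | starting material
8 | tert-butyl{[4-(5,5-dimethyl-1,3,2-dioxaborinan-2-yl)-3-{[4-(5,5-dimethyl-1,3,2-dioxaborinan-2-yl)-3-(triisopropylsilyloxy)benzyl]oxy}benzyl]oxy}dimethylsilane (achiral bis-boronate core) | CC1(C)COB(OC1)c2ccc(COc3cc(CO[Si](C)(C)C(C)(C)C)ccc3B4OCC(C)(C)CO4)cc2O[Si](C(C)C)(C(C)C)C(C)C | intermediate
9 | 1-bromo-3-methylbutane | CC(C)CCBr | starting material
10 | (S)-propylene oxide | C[C@H]1CO1 | starting material
11 | 3-methylbutylmagnesium bromide | CC(C)CC[Mg]Br | intermediate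
12 | (S)-6-methylheptan-2-ol | C[C@H](O)CCCC(C)C | intermediate
13 | 2,4,6-triisopropylbenzoyl chloride | CC(C)c1cc(C(C)C)c(C(=O)Cl)c(C(C)C)c1 | starting material
14 | sodium (S)-6-methylheptan-2-olate | [Na+].C[C@H]([O-])CCCC(C)C | intermediate
15 | (S)-6-methylheptan-2-yl 2,4,6-triisopropylbenzoate | C[C@H](OC(=O)c1c(C(C)C)cc(C(C)C)cc1C(C)C)CCCC(C)C | intermediate
16 | (S)-2-lithio-6-methylheptan-2-yl 2,4,6-triisopropylbenzoate | C[C@]([Li])(OC(=O)c1c(C(C)C)cc(C(C)C)cc1C(C)C)CCCC(C)C | intermediate
17 | dilithium bis-ate complex: each boron of 8 also bonded to C2 of an (S)-6-methyl-2-(2,4,6-triisopropylbenzoyloxy)heptan-2-yl group | [Li+].[Li+].CC(C)CCC[C@](C)(OC(=O)c1c(C(C)C)cc(C(C)C)cc1C(C)C)[B-]2(OCC(C)(C)CO2)c3ccc(COc4cc(CO[Si](C)(C)C(C)(C)C)ccc4[B-]5(OCC(C)(C)CO5)[C@@](C)(OC(=O)c6c(C(C)C)cc(C(C)C)cc6C(C)C)CCCC(C)C)cc3O[Si](C(C)C)(C(C)C)C(C)C | intermediate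
18 | tert-butyl{[4-[(R)-2-(5,5-dimethyl-1,3,2-dioxaborinan-2-yl)-6-methylheptan-2-yl]-3-{[4-[(R)-2-(5,5-dimethyl-1,3,2-dioxaborinan-2-yl)-6-methylheptan-2-yl]-3-(triisopropylsilyloxy)benzyl]oxy}benzyl]oxy}dimethylsilane | CC(C)CCC[C@](C)(B1OCC(C)(C)CO1)c2ccc(COc3cc(CO[Si](C)(C)C(C)(C)C)ccc3[C@@](C)(B4OCC(C)(C)CO4)CCCC(C)C)cc2O[Si](C(C)C)(C(C)C)C(C)C | intermediate
19 | (S)-2-{4-[(5-{[(tert-butyldimethylsilyl)oxy]methyl}-2-[(S)-2-hydroxy-6-methylheptan-2-yl]phenoxy)methyl]-2-(triisopropylsilyloxy)phenyl}-6-methylheptan-2-ol | CC(C)CCC[C@](C)(O)c1ccc(COc2cc(CO[Si](C)(C)C(C)(C)C)ccc2[C@@](C)(O)CCCC(C)C)cc1O[Si](C(C)C)(C(C)C)C(C)C | intermediate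
20 | Disydonol A, (S)-2-{2-hydroxy-4-[(2-[(S)-2-hydroxy-6-methylheptan-2-yl]-5-(hydroxymethyl)phenoxy)methyl]phenyl}-6-methylheptan-2-ol | CC(C)CCC[C@](C)(O)c1ccc(COc2cc(CO)ccc2[C@@](C)(O)CCCC(C)C)cc1O | target

Total step count: 11
Longest linear sequence: 9 steps (steps 1–6 and 9–11); the side-chain branch (steps 7 and 8) joins at step 9.

Steps most likely to fail

Step 9. The bulky tertiary carbanion may be captured slowly or incompletely by the two ortho-oxygenated aryl boron centres. The carbanion could then decay before the second arm has reacted, or ring oxygen could migrate in place of aryl on warming. The fallback reverses the polarity at each carbinol carbon, so that an unhindered primary alkyl boronic ester is both electrophile and migrating group. It sets out from 6 and comes back at 19.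
- Double Stille coupling of 6 with tributyl(1-ethoxyvinyl)stannane should give the bis(1-ethoxyvinyl) ether F1.
- Brief treatment with dilute oxalic acid should give the diketone F2.
- Noyori transfer hydrogenation with the (R,R)-TsDPEN–Ru catalyst should give the (R,R)-bis(1-arylethanol) F3.
- N,N-Diisopropylcarbamoyl chloride/Et3N should give the (R,R)-bis(carbamate) F4.
- F4 is doubly lithiated at the benzylic positions (s-BuLi, Et2O, −78 °C, retention; the carbamate-directed deprotonation should outrun attack at the ArCH2O group, and TIPS is the silyl group least prone to an O→C shift).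
- The dianion is trapped with 4-methylpentyl pinacol boronate F5, made by hydroboration of 4-methylpent-1-ene with pinacolborane.
- A MgBr2/MeOH-promoted 1,2-alkyl shift (inversion) should give the (R,R)-bis(tertiary pinacol boronate) F6, which has the same spatial arrangement as 18.
- Oxidation under the conditions of step 10 then leads to 19.

Step 6. The second borylation may stall, or the C–Br bond next to the bulky silyloxy group may be protodebrominated. The neopentyl glycol esters may also be partly hydrolysed during purification. The fallback replaces palladium catalysis by halogen–metal exchange and electrophilic borylation. It sets out from 6 and comes back at 8.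
- Bromine–magnesium exchange at both rings uses lithium tri-n-butylmagnesate (from n-BuMgCl and n-BuLi, THF, −10 °C). Arylmagnesium species should not trigger the silyl shift or Wittig rearrangement expected of aryllithiums.
- A B(OMe)3 quench and mild aqueous hydrolysis should give the bis(boronic acid) F7.
- Condensation of F7 with neopentyl glycol over MgSO4 in CH2Cl2 should give 8.

Step 8. Acyl transfer may be very slow because the two ortho isopropyl groups shield the carbonyl of 13. This would leave unreacted alkoxide and allow the acid chloride to hydrolyse on work-up. The fallback forms the ester C–O bond at the carbinol carbon instead of at the acyl carbon. It sets out from 9 and comes back at 15.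
- Grignard reagent 11, made from 9 as in step 7, opens commercial (R)-propylene oxide under copper catalysis to give (R)-6-methylheptan-2-ol F8.
- Mitsunobu esterification of F8 with commercial 2,4,6-triisopropylbenzoic acid (PPh3, DIAD, THF) proceeds by SN2 inversion and should deliver the (S)-ester 15.

Further compounds
F1 | step 9 | tert-butyl{[4-(1-ethoxyvinyl)-3-{[4-(1-ethoxyvinyl)-3-(triisopropylsilyloxy)benzyl]oxy}benzyl]oxy}dimethylsilane | C=C(OCC)c1ccc(COc2cc(CO[Si](C)(C)C(C)(C)C)ccc2C(=C)OCC)cc1O[Si](C(C)C)(C(C)C)C(C)C
F2 | step 9 | diketone (both Br of 6 replaced by acetyl) | CC(=O)c1ccc(COc2cc(CO[Si](C)(C)C(C)(C)C)ccc2C(C)=O)cc1O[Si](C(C)C)(C(C)C)C(C)C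
F3 | step 9 | (R,R)-bis(1-hydroxyethyl) compound | C[C@@H](O)c1ccc(COc2cc(CO[Si](C)(C)C(C)(C)C)ccc2[C@@H](C)O)cc1O[Si](C(C)C)(C(C)C)C(C)C
F4 | step 9 | (R,R)-bis(N,N-diisopropylcarbamate) of F3 | C[C@@H](OC(=O)N(C(C)C)C(C)C)c1ccc(COc2cc(CO[Si](C)(C)C(C)(C)C)ccc2[C@@H](C)OC(=O)N(C(C)C)C(C)C)cc1O[Si](C(C)C)(C(C)C)C(C)C
F5 | step 9 | 4,4,5,5-tetramethyl-2-(4-methylpentyl)-1,3,2-dioxaborolane | CC(C)CCCB1OC(C)(C)C(C)(C)O1
F6 | step 9 | (R,R)-bis(tertiary benzylic pinacol boronate), pinacol analogue of 18 | CC(C)CCC[C@](C)(B1OC(C)(C)C(C)(C)O1)c2ccc(COc3cc(CO[Si](C)(C)C(C)(C)C)ccc3[C@@](C)(B4OC(C)(C)C(C)(C)O4)CCCC(C)C)cc2O[Si](C(C)C)(C(C)C)C(C)C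
F7 | step 6 | bis(boronic acid) (both Br of 6 replaced by B(OH)2) | OB(O)c1ccc(COc2cc(CO[Si](C)(C)C(C)(C)C)ccc2B(O)O)cc1O[Si](C(C)C)(C(C)C)C(C)C
F8 | step 8 | (R)-6-methylheptan-2-ol | C[C@@H](O)CCCC(C)C
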